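**Retrosynthetic overview**
- The route rests on the (E)-trisubstituted C2'=C3' alkene (side chain numbered C1' benzylic to C15'). Its C3' methyl and its link through C1' to the 2-methylhydroquinone ring are made together, by syn methylalumination of a terminal C2'≡C3' alkyne and nickel-catalysed benzylation at C2'.
- Other disconnections: C12'–C13' (prenylbarium addition to a C12' aldehyde, then oxidation); C4'–C5' (asymmetric propargylation of a C5' enal); C5'–C6' and C7'–CH3 (methylalumination–hydroxymethylation of a C6'–C12' alkyne); C9'–C10' (copper-catalysed Grignard–tosylate coupling).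
- No ring is formed. The benzene ring comes from 3-methylsalicylic acid and is unmasked to the hydroquinone in the last step.
- C11' comes from methyl (S)-3-hydroxy-2-methylpropanoate (its ester carbon becomes C12'); C5' is set by a chiral phosphoric acid.

Key step: step 14

**Remarks on the chemistry**
- C12' is carried as a triethylsilyl ether, not a p-methoxybenzyl ether. Oxidative PMB removal after the coupling would have to spare the more electron-rich dimethoxyarene and its benzylic-allylic C1' methylene. Primary TES is cleaved by PPTS while the secondary TBS ether at C5' stays.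
- Assumption: the (R)-configured phosphoric acid is taken to direct the allenylboronate to the Re face of enal 12, as expected for aryl and alkenyl aldehydes; this gives (R) at C5'.

**Route**

Step 1
Reactants: 1 methyl (S)-3-hydroxy-2-methylpropanoate
Product: 2 methyl (S)-2-methyl-3-(tosyloxy)propanoate
Conditions: TsCl, pyridine, CH2Cl2, 0 °C
Reagents that add atoms: p-toluenesulfonyl chloride, Cc1ccc(cc1)S(=O)(=O)Cl
Why: Tosylation of the primary alcohol under mild base, which should not eliminate the β-sulfonyloxy ester, activates the carbon that becomes C10' without touching the stereocentre.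

Step 2
Reactants: 2 methyl (S)-2-methyl-3-(tosyloxy)propanoate
Product: 3 (R)-3-hydroxy-2-methylpropyl 4-methylbenzenesulfonate
Conditions: iBu2AlH, CH2Cl2, −78 → −20 °C; aq. potassium sodium tartrate
Reagents that add atoms: none
Why: Chemoselective hydride reduction of the ester to the primary alcohol (future C12') should leave the primary sulfonate intact at low temperature, and the non-basic reagent avoids β-elimination.

Step 3
Reactants: 3 (R)-3-hydroxy-2-methylpropyl 4-methylbenzenesulfonate
Product: 4 (R)-2-methyl-3-(triethylsilyloxy)propyl 4-methylbenzenesulfonate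
Conditions: TESCl, imidazole, CH2Cl2, 0 °C
Reagents that add atoms: chlorotriethylsilane, CC[Si](CC)(CC)Cl
Why: Standard silylation of a primary alcohol; a tosyl group cannot migrate, so the stereocentre cannot be scrambled through a symmetric diol derivative.

Step 4
Reactants: 4 (R)-2-methyl-3-(triethylsilyloxy)propyl 4-methylbenzenesulfonate; 5 (4-bromobut-1-yn-1-yl)trimethylsilane
Product: 7 (S)-triethyl{[2-methyl-7-(trimethylsilyl)hept-6-yn-1-yl]oxy}silane, via Grignard reagent 6 (not isolated)
Conditions: 5, Mg, THF, rt; then 4, Li2CuCl4 (5 mol %), THF, −20 °C → rt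
Reagents that add atoms: none
Why: Copper-catalysed sp3–sp3 cross-coupling of a primary alkyl Grignard reagent with a primary tosylate forms C9'–C10' by displacement at a carbon that is not the stereocentre.

Step 5
Reactants: 7 (S)-triethyl{[2-methyl-7-(trimethylsilyl)hept-6-yn-1-yl]oxy}silane
Product: 8 (S)-triethyl[(2-methylhept-6-yn-1-yl)oxy]silane
Conditions: K2CO3, MeOH, rt
Reagents that add atoms: none
Why: Methanolysis of the alkynyl C–Si bond should be much faster than cleavage of the primary triethylsilyl ether, freeing the terminal alkyne (protiodesilylation).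

Step 6
Reactants: 8 (S)-triethyl[(2-methylhept-6-yn-1-yl)oxy]silane
Product: 11 (2E,7S)-3,7-dimethyl-8-(triethylsilyloxy)oct-2-en-1-ol, via alkenyldimethylalane 9 (not isolated), via lithium alkenylalanate 10 (not isolated)
Conditions: AlMe3 (2 equiv), Cp2ZrCl2 (0.25 equiv), CH2Cl2, 0 °C → rt; volatiles removed, hexane; n-BuLi, 0 °C; (CH2O)n, THF, rt
Reagents that add atoms: trimethylaluminium, C[Al](C)C; paraformaldehyde (as formaldehyde), C=O
Why: Zirconium-catalysed syn methylalumination (Negishi carboalumination) places methyl on C7' and aluminium on C6', and the alanate formed with n-BuLi transfers its alkenyl group to formaldehyde with retention, fixing the (E)-C6'=C7' geometry.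

Step 7
Reactants: 11 (2E,7S)-3,7-dimethyl-8-(triethylsilyloxy)oct-2-en-1-ol
Product: 12 (2E,7S)-3,7-dimethyl-8-(triethylsilyloxy)oct-2-enal
Conditions: MnO2, CH2Cl2, rt
Reagents that add atoms: none
Why: Allylic oxidation with activated MnO2 is selective for the allylic alcohol and should preserve the alkene geometry and the silyl ether.

Step 8
Reactants: 12 (2E,7S)-3,7-dimethyl-8-(triethylsilyloxy)oct-2-enal; 13 allenylboronic acid pinacol ester
Product: 15 (4R,5E,10S)-6,10-dimethyl-11-(triethylsilyloxy)undec-5-en-1-yn-4-ol, via pinacol borate ester 14 (not isolated)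
Conditions: (R)-3,3'-bis(2,4,6-triisopropylphenyl)-1,1'-binaphthyl-2,2'-diyl hydrogen phosphate (10 mol %), 4 Å molecular sieves, toluene, −20 °C; aq. NaHCO3
Reagents that add atoms: none
Why: Brønsted acid-catalysed asymmetric propargylation, in which the allenylboronate reacts through its γ-carbon in a six-membered chair transition state with the phosphoric acid hydrogen-bonded to a boronate oxygen and the formyl hydrogen, should deliver the propargyl group to the Re face of the enal and set C5' as (R).

Step 9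
Reactants: 15 (4R,5E,10S)-6,10-dimethyl-11-(triethylsilyloxy)undec-5-en-1-yn-4-ol
Product: 16 (4R,5E,10S)-4-(tert-butyldimethylsilyloxy)-6,10-dimethyl-11-(triethylsilyloxy)undec-5-en-1-yne
Conditions: TBSCl, imidazole, DMF, rt
Reagents that add atoms: tert-butyldimethylsilyl chloride, CC(C)(C)[Si](C)(C)Cl
Why: Silylation of the secondary alcohol gives a C5' ether inert to AlMe3 and differentiated from the more labile primary triethylsilyl ether at C12'.

Step 10
Reactants: 17 3-methylsalicylic acid
Product: 19 2,5-dihydroxy-3-methylbenzoic acid, via aryl sulfate 18 (not isolated)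
Conditions: K2S2O8, aq. NaOH, 0 °C → rt; then HCl, 90 °C
Reagents that add atoms: potassium peroxodisulfate, [K+].[K+].[O-]S(=O)(=O)OOS(=O)(=O)[O-]
Why: Elbs persulfate oxidation attacks the phenolate para to oxygen (the only free para position), and acid hydrolysis of the aryl sulfate gives the hydroquinone acid.

Step 11
Reactants: 19 2,5-dihydroxy-3-methylbenzoic acid
Product: 20 methyl 2,5-dimethoxy-3-methylbenzoate
Conditions: MeI (excess), K2CO3, DMF, 50 °C, argon
Reagents that add atoms: iodomethane, CI
Why: Exhaustive O-methylation (Williamson etherification and carboxylate alkylation) protects both phenols as methyl ethers that tolerate AlMe3, n-BuLi and nickel.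

Step 12
Reactants: 20 methyl 2,5-dimethoxy-3-methylbenzoate
Product: 21 (2,5-dimethoxy-3-methylphenyl)methanol
Conditions: LiAlH4, THF, 0 °C
Reagents that add atoms: none
Why: Hydride reduction of the aryl ester to the benzylic alcohol.

Step 13
Reactants: 21 (2,5-dimethoxy-3-methylphenyl)methanol
Product: 22 1-(chloromethyl)-2,5-dimethoxy-3-methylbenzene
Conditions: SOCl2, CH2Cl2, 0 °C → rt
Reagents that add atoms: thionyl chloride, O=S(Cl)Cl
Why: Deoxychlorination through the chlorosulfite should be fast for an electron-rich benzylic alcohol.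

Step 14
Reactants: 16 (4R,5E,10S)-4-(tert-butyldimethylsilyloxy)-6,10-dimethyl-11-(triethylsilyloxy)undec-5-en-1-yne; 22 1-(chloromethyl)-2,5-dimethoxy-3-methylbenzene
Product: 24 tert-butyl{[(2E,5R,6E,11S)-1-(2,5-dimethoxy-3-methylphenyl)-3,7,11-trimethyl-12-(triethylsilyloxy)dodeca-2,6-dien-5-yl]oxy}dimethylsilane, via alkenyldimethylalane 23 (not isolated)
Conditions: AlMe3 (2.5 equiv), Cp2ZrCl2 (0.25 equiv), ClCH2CH2Cl, 0 °C → rt; volatiles removed in vacuo; then 22, NiCl2(PPh3)2 (5 mol %) reduced with n-BuLi (10 mol %) to zerovalent nickel, THF, rt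
Reagents that add atoms: trimethylaluminium, C[Al](C)C
Why: A methylzirconocene–aluminium species adds methyl and metal syn across the terminal C2'≡C3' alkyne with methyl at the internal carbon C3', and exchange to aluminium leaves the (E)-alkenylalane 23 (Negishi methylalumination). Zerovalent nickel then inserts into the benzylic C–Cl bond of 22, the alkenyl group passes from aluminium to nickel with retention, and reductive elimination forms C1'–C2'; this is the known one-flask coupling of alkenylalanes with benzylic chlorides. No ring is closed and no stereocentre is created; C5' and C11' are not involved. The step needs methyl at C3' (given by the terminal-alkyne regiochemistry under the zirconocene catalyst), the E geometry (syn addition followed by stereoretentive transmetalation) and alkenyl rather than methyl transfer to nickel (alkenyl migrates preferentially, and excess AlMe3 is stripped off before nickel is added). The arene enters as an sp3 electrophile, so its substitution pattern is fixed in 22, and both side-chain oxygens are silyl ethers that AlMe3 should not attack.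

Step 15
Reactants: 24 tert-butyl{[(2E,5R,6E,11S)-1-(2,5-dimethoxy-3-methylphenyl)-3,7,11-trimethyl-12-(triethylsilyloxy)dodeca-2,6-dien-5-yl]oxy}dimethylsilane
Product: 25 (2S,6E,8R,10E)-8-(tert-butyldimethylsilyloxy)-12-(2,5-dimethoxy-3-methylphenyl)-2,6,10-trimethyldodeca-6,10-dien-1-ol
Conditions: PPTS (0.2 equiv), MeOH/CH2Cl2, 0 °C
Reagents that add atoms: none
Why: Mild acid methanolysis should cleave the primary triethylsilyl ether much faster than the secondary tert-butyldimethylsilyl ether (selective desilylation), with no oxidant near the arene.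

Step 16
Reactants: 25 (2S,6E,8R,10E)-8-(tert-butyldimethylsilyloxy)-12-(2,5-dimethoxy-3-methylphenyl)-2,6,10-trimethyldodeca-6,10-dien-1-ol
Product: 26 (2S,6E,8R,10E)-8-(tert-butyldimethylsilyloxy)-12-(2,5-dimethoxy-3-methylphenyl)-2,6,10-trimethyldodeca-6,10-dienal
Conditions: Dess–Martin periodinane, NaHCO3, CH2Cl2, 0 °C → rt
Reagents that add atoms: none
Why: Buffered Dess–Martin oxidation gives the α-methyl aldehyde under near-neutral conditions that should not epimerise C11'; the aldehyde is used at once.

Step 17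
Reactants: 26 (2S,6E,8R,10E)-8-(tert-butyldimethylsilyloxy)-12-(2,5-dimethoxy-3-methylphenyl)-2,6,10-trimethyldodeca-6,10-dienal; 27 prenyl chloride (1-chloro-3-methylbut-2-ene)
Product: 29 (6S,10E,12R,14E)-12-(tert-butyldimethylsilyloxy)-16-(2,5-dimethoxy-3-methylphenyl)-2,6,10,14-tetramethylhexadeca-2,10,14-trien-5-ol (mixture of C5 epimers), via prenylbarium chloride 28 (not isolated)
Conditions: BaI2, Li, biphenyl, THF, rt (activated barium); 27, −78 °C; then 26, −78 °C
Reagents that add atoms: none
Why: Allylic barium reagents add to aldehydes through the less substituted α-carbon without allylic transposition (α-selective allylbarium addition), giving the linear prenyl carbinol; the new C12' carbinol centre is removed by the next oxidation.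

Step 18
Reactants: 29 (6S,10E,12R,14E)-12-(tert-butyldimethylsilyloxy)-16-(2,5-dimethoxy-3-methylphenyl)-2,6,10,14-tetramethylhexadeca-2,10,14-trien-5-ol
Product: 30 (6S,10E,12R,14E)-12-(tert-butyldimethylsilyloxy)-16-(2,5-dimethoxy-3-methylphenyl)-2,6,10,14-tetramethylhexadeca-2,10,14-trien-5-one
Conditions: Dess–Martin periodinane, NaHCO3, CH2Cl2, 0 °C
Reagents that add atoms: none
Why: Buffered Dess–Martin oxidation converts the homoallylic alcohol into the β,γ-unsaturated ketone without base or acid that would conjugate the C14'=C15' alkene or epimerise C11'.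

Step 19
Reactants: 30 (6S,10E,12R,14E)-12-(tert-butyldimethylsilyloxy)-16-(2,5-dimethoxy-3-methylphenyl)-2,6,10,14-tetramethylhexadeca-2,10,14-trien-5-one
Product: 31 (6S,10E,12R,14E)-16-(2,5-dimethoxy-3-methylphenyl)-12-hydroxy-2,6,10,14-tetramethylhexadeca-2,10,14-trien-5-one
Conditions: HF·pyridine, pyridine, THF, 0 °C → rt
Reagents that add atoms: none
Why: Buffered fluoride desilylation frees the C5' alcohol under weakly acidic conditions that should tolerate the β,γ-unsaturated ketone and its α-stereocentre.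

Step 20
Reactants: 31 (6S,10E,12R,14E)-16-(2,5-dimethoxy-3-methylphenyl)-12-hydroxy-2,6,10,14-tetramethylhexadeca-2,10,14-trien-5-one
Product: 33 (6S,10E,12R,14E)-16-(2,5-dihydroxy-3-methylphenyl)-12-hydroxy-2,6,10,14-tetramethylhexadeca-2,10,14-trien-5-one (CNP0255159.1), via benzoquinone 32 (not isolated)
Conditions: (NH4)2Ce(NO3)6, MeCN/H2O, 0 °C; extraction into EtOAc; then aq. Na2S2O4, rt, argon
Reagents that add atoms: water, O
Why: Oxidative demethylation of the 1,4-dimethoxyarene gives the single possible para-quinone within minutes at 0 °C, with the quinone oxygens coming from water, and dithionite reduction in the work-up gives the hydroquinone as the last operation.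

**Compound list**
1 | methyl (S)-3-hydroxy-2-methylpropanoate | COC(=O)[C@@H](C)CO | starting material
2 | methyl (S)-2-methyl-3-(tosyloxy)propanoate | COC(=O)[C@@H](C)COS(=O)(=O)c1ccc(C)cc1 | intermediate
3 | (R)-3-hydroxy-2-methylpropyl 4-methylbenzenesulfonate | OC[C@@H](C)COS(=O)(=O)c1ccc(C)cc1 | intermediate
4 | (R)-2-methyl-3-(triethylsilyloxy)propyl 4-methylbenzenesulfonate | CC[Si](CC)(CC)OC[C@@H](C)COS(=O)(=O)c1ccc(C)cc1 | intermediate
5 | (4-bromobut-1-yn-1-yl)trimethylsilane | C[Si](C)(C)C#CCCBr | starting material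
6 | [4-(trimethylsilyl)but-3-yn-1-yl]magnesium bromide | C[Si](C)(C)C#CCC[Mg]Br | intermediate
7 | (S)-triethyl{[2-methyl-7-(trimethylsilyl)hept-6-yn-1-yl]oxy}silane | CC[Si](CC)(CC)OC[C@@H](C)CCCC#C[Si](C)(C)C | intermediate
8 | (S)-triethyl[(2-methylhept-6-yn-1-yl)oxy]silane | CC[Si](CC)(CC)OC[C@@H](C)CCCC#C | intermediate
9 | dimethyl[(1E,6S)-2,6-dimethyl-7-(triethylsilyloxy)hept-1-en-1-yl]alane | CC[Si](CC)(CC)OC[C@@H](C)CCC/C(C)=C/[Al](C)C | intermediate
10 | lithium butyl(dimethyl)[(1E,6S)-2,6-dimethyl-7-(triethylsilyloxy)hept-1-en-1-yl]alanate | CC[Si](CC)(CC)OC[C@@H](C)CCC/C(C)=C/[Al-](C)(C)CCCC.[Li+] | intermediate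
11 | (2E,7S)-3,7-dimethyl-8-(triethylsilyloxy)oct-2-en-1-ol | CC[Si](CC)(CC)OC[C@@H](C)CCC/C(C)=C/CO | intermediate
12 | (2E,7S)-3,7-dimethyl-8-(triethylsilyloxy)oct-2-enal | CC[Si](CC)(CC)OC[C@@H](C)CCC/C(C)=C/C=O | intermediate
13 | allenylboronic acid pinacol ester | C=C=CB1OC(C)(C)C(C)(C)O1 | starting material
14 | pinacol borate ester of 15 | CC[Si](CC)(CC)OC[C@@H](C)CCC/C(C)=C/[C@H](OB1OC(C)(C)C(C)(C)O1)CC#C | intermediate
15 | (4R,5E,10S)-6,10-dimethyl-11-(triethylsilyloxy)undec-5-en-1-yn-4-ol | CC[Si](CC)(CC)OC[C@@H](C)CCC/C(C)=C/[C@H](O)CC#C | intermediate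
16 | (4R,5E,10S)-4-(tert-butyldimethylsilyloxy)-6,10-dimethyl-11-(triethylsilyloxy)undec-5-en-1-yne | CC[Si](CC)(CC)OC[C@@H](C)CCC/C(C)=C/[C@H](O[Si](C)(C)C(C)(C)C)CC#C | intermediate
17 | 3-methylsalicylic acid | Cc1cccc(C(=O)O)c1O | starting material
18 | potassium 3-carboxy-4-hydroxy-5-methylphenyl sulfate | Cc1cc(OS(=O)(=O)[O-])cc(C(=O)O)c1O.[K+] | intermediate
19 | 2,5-dihydroxy-3-methylbenzoic acid | Cc1cc(O)cc(C(=O)O)c1O | intermediate
20 | methyl 2,5-dimethoxy-3-methylbenzoate | COC(=O)c1cc(OC)cc(C)c1OC | intermediate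
21 | (2,5-dimethoxy-3-methylphenyl)methanol | OCc1cc(OC)cc(C)c1OC | intermediate
22 | 1-(chloromethyl)-2,5-dimethoxy-3-methylbenzene | ClCc1cc(OC)cc(C)c1OC | intermediate
23 | (E)-alkenyldimethylalane from 16 | CC[Si](CC)(CC)OC[C@@H](C)CCC/C(C)=C/[C@H](O[Si](C)(C)C(C)(C)C)C/C(C)=C/[Al](C)C | intermediate
24 | tert-butyl{[(2E,5R,6E,11S)-1-(2,5-dimethoxy-3-methylphenyl)-3,7,11-trimethyl-12-(triethylsilyloxy)dodeca-2,6-dien-5-yl]oxy}dimethylsilane | CC[Si](CC)(CC)OC[C@@H](C)CCC/C(C)=C/[C@H](O[Si](C)(C)C(C)(C)C)C/C(C)=C/Cc1cc(OC)cc(C)c1OC | intermediate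
25 | (2S,6E,8R,10E)-8-(tert-butyldimethylsilyloxy)-12-(2,5-dimethoxy-3-methylphenyl)-2,6,10-trimethyldodeca-6,10-dien-1-ol | OC[C@@H](C)CCC/C(C)=C/[C@H](O[Si](C)(C)C(C)(C)C)C/C(C)=C/Cc1cc(OC)cc(C)c1OC | intermediate
26 | (2S,6E,8R,10E)-8-(tert-butyldimethylsilyloxy)-12-(2,5-dimethoxy-3-methylphenyl)-2,6,10-trimethyldodeca-6,10-dienal | O=C[C@@H](C)CCC/C(C)=C/[C@H](O[Si](C)(C)C(C)(C)C)C/C(C)=C/Cc1cc(OC)cc(C)c1OC | intermediate
27 | prenyl chloride (1-chloro-3-methylbut-2-ene) | CC(C)=CCCl | starting material
28 | prenylbarium chloride | CC(C)=CC[Ba]Cl | intermediate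
29 | (6S,10E,12R,14E)-12-(tert-butyldimethylsilyloxy)-16-(2,5-dimethoxy-3-methylphenyl)-2,6,10,14-tetramethylhexadeca-2,10,14-trien-5-ol (C5 epimers) | CC(C)=CCC(O)[C@@H](C)CCC/C(C)=C/[C@H](O[Si](C)(C)C(C)(C)C)C/C(C)=C/Cc1cc(OC)cc(C)c1OC | intermediate
30 | (6S,10E,12R,14E)-12-(tert-butyldimethylsilyloxy)-16-(2,5-dimethoxy-3-methylphenyl)-2,6,10,14-tetramethylhexadeca-2,10,14-trien-5-one | CC(C)=CCC(=O)[C@@H](C)CCC/C(C)=C/[C@H](O[Si](C)(C)C(C)(C)C)C/C(C)=C/Cc1cc(OC)cc(C)c1OC | intermediate
31 | (6S,10E,12R,14E)-16-(2,5-dimethoxy-3-methylphenyl)-12-hydroxy-2,6,10,14-tetramethylhexadeca-2,10,14-trien-5-one | CC(C)=CCC(=O)[C@@H](C)CCC/C(C)=C/[C@H](O)C/C(C)=C/Cc1cc(OC)cc(C)c1OC | intermediate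
32 | 2-[(2E,5R,6E,11S)-5-hydroxy-3,7,11,15-tetramethyl-12-oxohexadeca-2,6,14-trien-1-yl]-6-methylcyclohexa-2,5-diene-1,4-dione | CC(C)=CCC(=O)[C@@H](C)CCC/C(C)=C/[C@H](O)C/C(C)=C/CC1=CC(=O)C=C(C)C1=O | intermediate
33 | (6S,10E,12R,14E)-16-(2,5-dihydroxy-3-methylphenyl)-12-hydroxy-2,6,10,14-tetramethylhexadeca-2,10,14-trien-5-one (CNP0255159.1) | CC(C)=CCC(=O)[C@@H](C)CCC/C(C)=C/[C@H](O)C/C(C)=C/Cc1cc(O)cc(C)c1O | target

**Step count**
Total: 20 steps. Longest linear sequence: 16 steps (steps 1–9 and 14–20); the arene branch (steps 10–13) joins at step 14.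

**Steps most likely to fail**

1. Step 14. Methyl instead of alkenyl may be transferred to the benzylnickel intermediate if AlMe3 is not fully removed, the benzylic chloride may homocouple, and the Lewis-acidic medium may ionise the allylic C5' silyl ether during carboalumination. The fallback sets out from 16 and 22 and comes back at 24. The methylalumination of 16 is run as before, but alane 23 is quenched with I2 at −30 °C and the (1E,4R,5E,10S)-4-(tert-butyldimethylsilyloxy)-1-iodo-2,6,10-trimethyl-11-(triethylsilyloxy)undeca-1,5-diene F1 is isolated and purified. Separately, 22 is converted with Zn dust and LiCl in THF into (2,5-dimethoxy-3-methylbenzyl)zinc chloride F2. Negishi coupling of F1 with F2 under Pd(PPh3)4 in THF should give 24 with retention of the alkene geometry and no aluminium methyl groups present in the coupling.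

2. Step 17. The prenyl metal may react with allylic transposition (γ-attack), or the basic reagent may epimerise the α-methyl aldehyde at C11'. The fallback sets out from 26 and comes back at 30, bypassing 29. Commercial (3-methylbut-2-en-1-yl) phenyl sulfone is lithiated with n-BuLi in THF at −78 °C and added through its sulfonyl-bearing carbon to 26, giving the β-hydroxy sulfone (6S,10E,12R,14E)-12-(tert-butyldimethylsilyloxy)-16-(2,5-dimethoxy-3-methylphenyl)-2,6,10,14-tetramethyl-4-(phenylsulfonyl)hexadeca-2,10,14-trien-5-ol F3 as a diastereomer mixture. Dess–Martin oxidation gives the β-keto sulfone F4. Reductive desulfonylation with SmI2 in THF/MeOH at −78 °C, with α-protonation of the dienolate, should give the β,γ-unsaturated ketone 30.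

3. Step 8. Facial discrimination by the phosphoric acid may be poor on the β,β-disubstituted enal, giving low enantiomeric purity at C5'. The fallback sets out from 12 and comes back at 16. An acetate aldol addition of (S)-3-acetyl-4-isopropyl-1,3-thiazolidine-2-thione (TiCl4, iPr2NEt, CH2Cl2, −78 °C) to 12 through a chelated chair transition state is expected to attack the Re face and give (S)-3-[(3R,4E,9S)-3-hydroxy-5,9-dimethyl-10-(triethylsilyloxy)dec-4-enoyl]-4-isopropyl-1,3-thiazolidine-2-thione F5; the minor diastereomer can be removed by chromatography. Silylation (TBSOTf, 2,6-lutidine) gives the silyl ether F6. iBu2AlH at −78 °C releases the auxiliary and gives (3R,4E,9S)-3-(tert-butyldimethylsilyloxy)-5,9-dimethyl-10-(triethylsilyloxy)dec-4-enal F7. Ohira–Bestmann homologation (dimethyl (1-diazo-2-oxopropyl)phosphonate, K2CO3, MeOH) then gives alkyne 16.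

**Further compounds**
F1 | step 14 | (1E,4R,5E,10S)-4-(tert-butyldimethylsilyloxy)-1-iodo-2,6,10-trimethyl-11-(triethylsilyloxy)undeca-1,5-diene | CC[Si](CC)(CC)OC[C@@H](C)CCC/C(C)=C/[C@H](O[Si](C)(C)C(C)(C)C)C/C(C)=C/I
F2 | step 14 | (2,5-dimethoxy-3-methylbenzyl)zinc chloride | Cl[Zn]Cc1cc(OC)cc(C)c1OC
F3 | step 17 | (6S,10E,12R,14E)-12-(tert-butyldimethylsilyloxy)-16-(2,5-dimethoxy-3-methylphenyl)-2,6,10,14-tetramethyl-4-(phenylsulfonyl)hexadeca-2,10,14-trien-5-ol (diastereomer mixture at C4 and C5) | CC(C)=CC(S(=O)(=O)c1ccccc1)C(O)[C@@H](C)CCC/C(C)=C/[C@H](O[Si](C)(C)C(C)(C)C)C/C(C)=C/Cc1cc(OC)cc(C)c1OC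
F4 | step 17 | (6S,10E,12R,14E)-12-(tert-butyldimethylsilyloxy)-16-(2,5-dimethoxy-3-methylphenyl)-2,6,10,14-tetramethyl-4-(phenylsulfonyl)hexadeca-2,10,14-trien-5-one (C4 epimers) | CC(C)=CC(S(=O)(=O)c1ccccc1)C(=O)[C@@H](C)CCC/C(C)=C/[C@H](O[Si](C)(C)C(C)(C)C)C/C(C)=C/Cc1cc(OC)cc(C)c1OC
F5 | step 8 | (S)-3-[(3R,4E,9S)-3-hydroxy-5,9-dimethyl-10-(triethylsilyloxy)dec-4-enoyl]-4-isopropyl-1,3-thiazolidine-2-thione | CC[Si](CC)(CC)OC[C@@H](C)CCC/C(C)=C/[C@H](O)CC(=O)N1[C@@H](C(C)C)CSC1=S
F6 | step 8 | (S)-3-[(3R,4E,9S)-3-(tert-butyldimethylsilyloxy)-5,9-dimethyl-10-(triethylsilyloxy)dec-4-enoyl]-4-isopropyl-1,3-thiazolidine-2-thione | CC[Si](CC)(CC)OC[C@@H](C)CCC/C(C)=C/[C@H](O[Si](C)(C)C(C)(C)C)CC(=O)N1[C@@H](C(C)C)CSC1=S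
F7 | step 8 | (3R,4E,9S)-3-(tert-butyldimethylsilyloxy)-5,9-dimethyl-10-(triethylsilyloxy)dec-4-enal | CC[Si](CC)(CC)OC[C@@H](C)CCC/C(C)=C/[C@H](O[Si](C)(C)C(C)(C)C)CC=O
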